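**Plan**

1. Retrosynthesis: the five O–benzyl bonds are cut last. Then the carbinol C–aryl bond and the indane C1–C2 bond are cut together, back to a 1,2-dihydronaphthalene 3,4-oxide plus an aryl Grignard reagent. The six-membered ring is then cut at its aryl–C1 bond (Friedel–Crafts), the 1,4-dioxygenated chain at its acyl–C bond (Stetter), and the enone at its C=C bond (aldol).
2. Enabling feature: in the indane ring (C1, C2, C3, C3a, C7a) the benzylic carbon C1 sits between C7a of the resorcinol ring (ring A) and C2 and carries an exocyclic oxygenated carbon. C7a–C1(–CHO)–C2 is the product pattern of a halohydrin semipinacol 1,2-shift in a tetralin epoxide whose six-membered ring holds the future carbinol carbon as its sixth atom.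
3. Forward: chalcone, then 1,4-diketone, then diol. Ring A closes the six-membered ring, and dehydration gives the trans-1,2-diaryl-1,2-dihydronaphthalene. Epoxidation follows, then ring contraction to the indane carbaldehyde with aryl addition in the same flask, then hydrogenolysis.
4. Stereochemistry: the carbon bearing the 3,5-dioxygenated aryl group comes from the asymmetric Stetter reaction. The neighbouring diarylmethine is set trans in the cyclisation. The epoxide forms anti to the adjacent aryl group. Indane C1 follows from two inversions at the benzylic carbon, and the carbinol from Felkin–Anh addition.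

Key step: step 6

Assumption: diol 6 and intermediate 7 are carried as mixtures of carbinol epimers, since these centres are destroyed in step 4; the sense of induction in step 2 is taken to be selectable through the catalyst enantiomer.

**Step 1**
Reactants: 1 1-[3,5-bis(benzyloxy)phenyl]ethan-1-one; 2 3,5-bis(benzyloxy)benzaldehyde
Product: 3 (E)-1,3-bis[3,5-bis(benzyloxy)phenyl]prop-2-en-1-one
Conditions: NaOH (aq), EtOH/THF, 23 °C
Reagents that add atoms: none
Why: Claisen–Schmidt condensation of a methyl ketone with a non-enolisable aldehyde should give the E-enone after elimination under thermodynamic control.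

**Step 2**
Reactants: 3 (E)-1,3-bis[3,5-bis(benzyloxy)phenyl]prop-2-en-1-one; 4 4-(benzyloxy)benzaldehyde
Product: 5 (2S)-1-[4-(benzyloxy)phenyl]-2,4-bis[3,5-bis(benzyloxy)phenyl]butane-1,4-dione
Conditions: chiral bicyclic triazolium tetrafluoroborate precatalyst (pyroglutamate-derived, 10 mol %, enantiomer giving the 2S product), Cs2CO3 (10 mol %), THF, 0 °C; recrystallisation
Reagents that add atoms: none
Why: In this asymmetric intermolecular Stetter reaction the triazolylidene turns 4 into an acyl anion equivalent that adds to the β-carbon of enone 3, the chiral carbene selecting the enone face and so setting C2, and crystallisation should raise the enantiomeric purity.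

**Step 3**
Reactants: 5 (2S)-1-[4-(benzyloxy)phenyl]-2,4-bis[3,5-bis(benzyloxy)phenyl]butane-1,4-dione
Product: 6 (2S)-1-[4-(benzyloxy)phenyl]-2,4-bis[3,5-bis(benzyloxy)phenyl]butane-1,4-diol
Conditions: NaBH4, CeCl3·7H2O, MeOH/THF, −40 °C
Reagents that add atoms: none
Why: Luche-type borohydride reduction of both aryl ketones is fast and weakly basic, so the α-aryl centre should survive, and the two new carbinol centres need no control.

**Step 4**
Reactants: 6 (2S)-1-[4-(benzyloxy)phenyl]-2,4-bis[3,5-bis(benzyloxy)phenyl]butane-1,4-diol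
Product: 8 (1R,2R)-6,8-bis(benzyloxy)-1-[4-(benzyloxy)phenyl]-2-[3,5-bis(benzyloxy)phenyl]-1,2-dihydronaphthalene, via tetralin-1-ol 7 (not isolated)
Conditions: p-TsOH·H2O (20 mol %), PhMe, 23 °C, then 80 °C
Reagents that add atoms: none
Why: Acid ionises only the 4-alkoxybenzylic carbinol, and the cation is captured by the ortho carbon of the chain-terminal 3,5-dibenzyloxyphenyl ring in an intramolecular Friedel–Crafts alkylation (six-membered ring, aryl groups trans through a chair-like transition state, any tetrahydrofuran formed by hydroxyl capture re-ionising to the same cation), after which E1 dehydration of the remaining benzylic alcohol gives the styrene-type alkene.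

**Step 5**
Reactants: 8 (1R,2R)-6,8-bis(benzyloxy)-1-[4-(benzyloxy)phenyl]-2-[3,5-bis(benzyloxy)phenyl]-1,2-dihydronaphthalene
Product: 9 (1aR,2R,3R,7bS)-4,6-bis(benzyloxy)-3-[4-(benzyloxy)phenyl]-2-[3,5-bis(benzyloxy)phenyl]-1a,2,3,7b-tetrahydronaphtho[1,2-b]oxirene
Conditions: dimethyldioxirane, acetone/CH2Cl2, −20 °C
Reagents that add atoms: dimethyldioxirane CC1(C)OO1
Why: Neutral dioxirane epoxidation of the cis-disubstituted styrene-type alkene should deliver oxygen to the face anti to the pseudoaxial aryl group on the adjacent allylic carbon, which fixes both epoxide carbons.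

**Step 6**
Reactants: 9 (1aR,2R,3R,7bS)-4,6-bis(benzyloxy)-3-[4-(benzyloxy)phenyl]-2-[3,5-bis(benzyloxy)phenyl]-1a,2,3,7b-tetrahydronaphtho[1,2-b]oxirene; 10 [4-(benzyloxy)phenyl]magnesium bromide
Product: 13 (R)-[(1S,2S,3R)-4,6-bis(benzyloxy)-3-[4-(benzyloxy)phenyl]-2-[3,5-bis(benzyloxy)phenyl]-2,3-dihydro-1H-inden-1-yl][4-(benzyloxy)phenyl]methanol, via bromohydrin magnesium alkoxide 11 (not isolated), via indane-1-carbaldehyde 12 (not isolated)
Conditions: MgBr2·OEt2, PhMe/Et2O, 0 to 23 °C; then 10, THF, −78 °C; pH 7 buffer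
Reagents that add atoms: none
Why: Bromide from MgBr2 should open the activated epoxide at the benzylic carbon C7b with inversion (trans-diaxial) to give 11, whose alkoxide then drives a semipinacol 1,2-shift of the ring bond C1a–C2 to C7b anti to C–Br, expelling bromide and leaving the old C1a as the exocyclic formyl carbon of 12, which 10 then captures. The closest known reaction type is the magnesium halide-mediated rearrangement of cycloalkene oxides to ring-contracted aldehydes and their capture by a Grignard reagent in the same flask. The five-membered ring is not closed by a cyclisation but arises from the six-membered ring by this 1,2-alkyl shift, a contraction by one carbon. Indane C1 is set by the two successive inversions at the benzylic carbon, so the formyl group ends on the face opposite to the epoxide oxygen, cis to the C2 aryl and trans to the C3 aryl; the carbinol centre is set by Felkin–Anh addition with the fused aryl carbon anti to the incoming aryl group and attack past C1–H. The step needs bromide attack at the benzylic carbon only and carbon migration in place of hydride migration: in the trans-bromohydrin the carbinol hydrogen is syn to bromine and cannot shift, and the two meta benzyloxy groups of ring A do not stabilise a benzylic cation, which disfavours ionisation and scrambling.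

**Step 7**
Reactants: 13 (R)-[(1S,2S,3R)-4,6-bis(benzyloxy)-3-[4-(benzyloxy)phenyl]-2-[3,5-bis(benzyloxy)phenyl]-2,3-dihydro-1H-inden-1-yl][4-(benzyloxy)phenyl]methanol
Product: 14 (1S,2S,3R)-2-(3,5-dihydroxyphenyl)-1-[(R)-hydroxy(4-hydroxyphenyl)methyl]-3-(4-hydroxyphenyl)-2,3-dihydro-1H-indene-4,6-diol
Conditions: H2 (1 atm), 10% Pd/C, EtOAc/MeOH, 23 °C
Reagents that add atoms: none
Why: Neutral hydrogenolysis should cleave the five phenolic benzyl ethers much faster than the secondary benzylic C–OH bond, and the absence of acid avoids ionisation of the 4-hydroxybenzylic alcohol, so no stereocentre is touched.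

**Compound list**

1 | 1-[3,5-bis(benzyloxy)phenyl]ethan-1-one | CC(=O)c1cc(OCc2ccccc2)cc(OCc2ccccc2)c1 | starting material
2 | 3,5-bis(benzyloxy)benzaldehyde | O=Cc1cc(OCc2ccccc2)cc(OCc2ccccc2)c1 | starting material
3 | (E)-1,3-bis[3,5-bis(benzyloxy)phenyl]prop-2-en-1-one | O=C(/C=C/c1cc(OCc2ccccc2)cc(OCc2ccccc2)c1)c1cc(OCc2ccccc2)cc(OCc2ccccc2)c1 | intermediate
4 | 4-(benzyloxy)benzaldehyde | O=Cc1ccc(OCc2ccccc2)cc1 | starting material
5 | (2S)-1-[4-(benzyloxy)phenyl]-2,4-bis[3,5-bis(benzyloxy)phenyl]butane-1,4-dione | O=C(C[C@H](C(=O)c1ccc(OCc2ccccc2)cc1)c1cc(OCc2ccccc2)cc(OCc2ccccc2)c1)c1cc(OCc2ccccc2)cc(OCc2ccccc2)c1 | intermediate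
6 | (2S)-1-[4-(benzyloxy)phenyl]-2,4-bis[3,5-bis(benzyloxy)phenyl]butane-1,4-diol, epimer mixture at C1 and C4 | OC(C[C@H](C(O)c1ccc(OCc2ccccc2)cc1)c1cc(OCc2ccccc2)cc(OCc2ccccc2)c1)c1cc(OCc2ccccc2)cc(OCc2ccccc2)c1 | intermediate
7 | (3R,4R)-5,7-bis(benzyloxy)-4-[4-(benzyloxy)phenyl]-3-[3,5-bis(benzyloxy)phenyl]-1,2,3,4-tetrahydronaphthalen-1-ol, 3,4-trans, C1 epimers | C(Oc1ccc(cc1)[C@@H]1c2c(OCc3ccccc3)cc(OCc3ccccc3)cc2C(O)C[C@H]1c1cc(OCc2ccccc2)cc(OCc2ccccc2)c1)c1ccccc1 | intermediate
8 | (1R,2R)-6,8-bis(benzyloxy)-1-[4-(benzyloxy)phenyl]-2-[3,5-bis(benzyloxy)phenyl]-1,2-dihydronaphthalene, trans | C(Oc1ccc(cc1)[C@@H]1c2c(OCc3ccccc3)cc(OCc3ccccc3)cc2C=C[C@H]1c1cc(OCc2ccccc2)cc(OCc2ccccc2)c1)c1ccccc1 | intermediate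
9 | (1aR,2R,3R,7bS)-4,6-bis(benzyloxy)-3-[4-(benzyloxy)phenyl]-2-[3,5-bis(benzyloxy)phenyl]-1a,2,3,7b-tetrahydronaphtho[1,2-b]oxirene, oxygen anti to the C2 aryl | C(Oc1ccc(cc1)[C@@H]1c2c(OCc3ccccc3)cc(OCc3ccccc3)cc2[C@@H]2O[C@@H]2[C@H]1c1cc(OCc2ccccc2)cc(OCc2ccccc2)c1)c1ccccc1 | intermediate
10 | [4-(benzyloxy)phenyl]magnesium bromide | Br[Mg]c1ccc(OCc2ccccc2)cc1 | starting material
11 | bromomagnesium (1R,2R,3R,4R)-5,7-bis(benzyloxy)-4-[4-(benzyloxy)phenyl]-3-[3,5-bis(benzyloxy)phenyl]-1-bromo-1,2,3,4-tetrahydronaphthalen-2-olate, Br and O trans | C(Oc1ccc(cc1)[C@@H]1c2c(OCc3ccccc3)cc(OCc3ccccc3)cc2[C@@H](Br)[C@H](O[Mg]Br)[C@H]1c1cc(OCc2ccccc2)cc(OCc2ccccc2)c1)c1ccccc1 | intermediate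
12 | (1S,2S,3R)-4,6-bis(benzyloxy)-3-[4-(benzyloxy)phenyl]-2-[3,5-bis(benzyloxy)phenyl]-2,3-dihydro-1H-indene-1-carbaldehyde, 1,2-cis and 2,3-trans | C(Oc1ccc(cc1)[C@@H]1c2c(OCc3ccccc3)cc(OCc3ccccc3)cc2[C@@H](C=O)[C@H]1c1cc(OCc2ccccc2)cc(OCc2ccccc2)c1)c1ccccc1 | intermediate
13 | (R)-[(1S,2S,3R)-4,6-bis(benzyloxy)-3-[4-(benzyloxy)phenyl]-2-[3,5-bis(benzyloxy)phenyl]-2,3-dihydro-1H-inden-1-yl][4-(benzyloxy)phenyl]methanol | C(Oc1ccc(cc1)[C@@H]1c2c(OCc3ccccc3)cc(OCc3ccccc3)cc2[C@@H]([C@@H](O)c2ccc(OCc3ccccc3)cc2)[C@H]1c1cc(OCc2ccccc2)cc(OCc2ccccc2)c1)c1ccccc1 | intermediate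
14 | (1S,2S,3R)-2-(3,5-dihydroxyphenyl)-1-[(R)-hydroxy(4-hydroxyphenyl)methyl]-3-(4-hydroxyphenyl)-2,3-dihydro-1H-indene-4,6-diol | Oc1ccc([C@@H]2c3c(O)cc(O)cc3[C@@H]([C@@H](O)c3ccc(O)cc3)[C@H]2c2cc(O)cc(O)c2)cc1 | target

**Count**

Total steps: 7. Longest linear sequence: 7 steps (from 1 or 2 to 14).

**Steps most likely to fail**

Step 6. Configuration may be lost at either new centre. Exchange or ionisation at the benzylic C–Br bond of 11 before the 1,2-shift would lead to the C1 epimer or to a hydride shift, and 10 may attack the other carbonyl face of 12. The fallback sets out from 9 and comes back at 13. The same cascade is run without regard to selectivity and the carbinols are taken on as the stereoisomer mixture F1. Dess–Martin periodinane (NaHCO3, CH2Cl2) should give the aryl ketone as its C1 epimers F2. KN(SiMe3)2 (THF, −78 °C) should convert both epimers into the one potassium enolate F3. Kinetic protonation with AcOH at −78 °C, from the face anti to the C2 aryl, should give the contra-thermodynamic cis ketone F4. Corey–Bakshi–Shibata reduction with 2-methyl-CBS-oxazaborolidine and BH3·SMe2 (toluene, −40 °C), the catalyst enantiomer chosen to give the required R alcohol, should then set the carbinol under reagent control and return 13.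

Step 5. Oxygen may be delivered mainly to the face syn to the C2 aryl, if the pseudoaxial C1 aryl controls the approach. The fallback sets out from 8 and comes back at 12, using the stereocomplementary ring contraction. The trivalent iodine reagent PhI(OH)OTs in MeOH/HC(OMe)3 at −10 °C should add iodine to C3 on that same face, and the fused aryl carbon C4a then migrates from C4 to C3 with one inversion. This should give the dimethyl acetal F5 with the acetal carbon cis to the C2 aryl. Unmasking with TESOTf/2,4,6-collidine and then water should give 12, which is treated with 10 at −78 °C as in step 6.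

Step 2. The carbene catalyst may discriminate the enone faces poorly, or the α-aryl ketone may racemise under base. The fallback sets out from 3 and 4 and comes back at 6. An achiral Stetter reaction (3-benzyl-5-(2-hydroxyethyl)-4-methylthiazolium chloride, Et3N, EtOH, 70 °C) should give the racemic diketone F6. Hydrogenation with RuCl2[(R)-xylbinap][(R)-daipen] or its enantiomer (t-BuOK, i-PrOH, H2) should reduce both ketones with dynamic kinetic resolution of the base-labile α-aryl centre and so give 6 in the 2S series.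

**Further compounds**

F1 | step 6 | [(2S,3R)-4,6-bis(benzyloxy)-3-[4-(benzyloxy)phenyl]-2-[3,5-bis(benzyloxy)phenyl]-2,3-dihydro-1H-inden-1-yl][4-(benzyloxy)phenyl]methanol, mixture at C1 and at the carbinol carbon | C(Oc1ccc(cc1)[C@@H]1c2c(OCc3ccccc3)cc(OCc3ccccc3)cc2C(C(O)c2ccc(OCc3ccccc3)cc2)[C@H]1c1cc(OCc2ccccc2)cc(OCc2ccccc2)c1)c1ccccc1
F2 | step 6 | [(2S,3R)-4,6-bis(benzyloxy)-3-[4-(benzyloxy)phenyl]-2-[3,5-bis(benzyloxy)phenyl]-2,3-dihydro-1H-inden-1-yl][4-(benzyloxy)phenyl]methanone, C1 epimers | C(Oc1ccc(cc1)[C@@H]1c2c(OCc3ccccc3)cc(OCc3ccccc3)cc2C(C(=O)c2ccc(OCc3ccccc3)cc2)[C@H]1c1cc(OCc2ccccc2)cc(OCc2ccccc2)c1)c1ccccc1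
F3 | step 6 | potassium enolate of F2, exocyclic C1=C(O)Ar double bond | C(Oc1ccc(cc1)[C@@H]1c2c(OCc3ccccc3)cc(OCc3ccccc3)cc2C(=C([O-])c2ccc(OCc3ccccc3)cc2)[C@H]1c1cc(OCc2ccccc2)cc(OCc2ccccc2)c1)c1ccccc1.[K+]
F4 | step 6 | [(1S,2S,3R)-4,6-bis(benzyloxy)-3-[4-(benzyloxy)phenyl]-2-[3,5-bis(benzyloxy)phenyl]-2,3-dihydro-1H-inden-1-yl][4-(benzyloxy)phenyl]methanone, 1,2-cis | C(Oc1ccc(cc1)[C@@H]1c2c(OCc3ccccc3)cc(OCc3ccccc3)cc2[C@@H](C(=O)c2ccc(OCc3ccccc3)cc2)[C@H]1c1cc(OCc2ccccc2)cc(OCc2ccccc2)c1)c1ccccc1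
F5 | step 5 | (1S,2S,3R)-4,6-bis(benzyloxy)-3-[4-(benzyloxy)phenyl]-2-[3,5-bis(benzyloxy)phenyl]-1-(dimethoxymethyl)-2,3-dihydro-1H-indene | C(Oc1ccc(cc1)[C@@H]1c2c(OCc3ccccc3)cc(OCc3ccccc3)cc2[C@@H](C(OC)OC)[C@H]1c1cc(OCc2ccccc2)cc(OCc2ccccc2)c1)c1ccccc1
F6 | step 2 | racemic 1-[4-(benzyloxy)phenyl]-2,4-bis[3,5-bis(benzyloxy)phenyl]butane-1,4-dione | O=C(CC(C(=O)c1ccc(OCc2ccccc2)cc1)c1cc(OCc2ccccc2)cc(OCc2ccccc2)c1)c1cc(OCc2ccccc2)cc(OCc2ccccc2)c1
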